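Ring B is disconnected at C4–C4a and C8a–C1, which releases ring A as guaiacol. The feature exploited is that C8a lies para to the C6 hydroxyl and its neighbour C4a para to the C7 methoxy group. These are the two innately nucleophilic carbons of guaiacol, and C1–C4 is a 1,4-dielectrophile. The dielectrophile is hidden in an enantioenriched donor–acceptor cyclopropane triester (ring carbons C1, C2, C3; one geminal ester is C4). In one acid-mediated operation guaiacol opens the cyclopropane at C1 with inversion and is acylated by C4, a formal [4+2] annulation that builds ring B. C1 then dictates C2 and C3 by equilibration.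

Key step: step 4

Remark on numbering and configuration: tetralin numbering is used throughout.
- C1 is the CH bearing ring C. C2 and C3 are the CH groups bearing the hydroxymethyl carbons C9 and C9'. C4 is the CH2.
- Ring A is C4a–C8a, ring B is the saturated ring, and ring C is the pendant aryl.
- The SMILES decodes as (1S,2R,3R), that is 1,2-trans-2,3-trans, with OH on C6 and OMe on C7.

Step 1
Reactants: 1 coniferaldehyde
Product: 2 (E)-3-methoxy-4-(methylsulfonyloxy)cinnamaldehyde
Conditions: MsCl (1.1 equiv), Et3N (1.3 equiv), CH2Cl2, 0 °C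
Reagents that add atoms: methanesulfonyl chloride, CS(=O)(=O)Cl
Why: Sulfonylation of the phenol installs an acid-proof, electron-withdrawing mesylate that prevents phenoxide chemistry in step 2 and later distinguishes ring C from ring A.

Step 2
Reactants: 2 (E)-3-methoxy-4-(methylsulfonyloxy)cinnamaldehyde; 3 dimethyl bromomalonate
Product: 4 dimethyl (2S,3R)-2-formyl-3-[3-methoxy-4-(methylsulfonyloxy)phenyl]cyclopropane-1,1-dicarboxylate
Conditions: (R)-α,α-diphenylprolinol trimethylsilyl ether (20 mol %), 2,6-lutidine (1.1 equiv), CH2Cl2, 0 °C to rt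
Reagents that add atoms: none
Why: In this iminium–enamine Michael-initiated ring closure the malonate adds to the β-carbon of the E-iminium ion on the face left open by the CPh2OSiMe3 group of the R catalyst (this sets the future C1), and the enamine then displaces bromide on the same face, so aryl and formyl end up trans.

Step 3
Reactants: 4 dimethyl (2S,3R)-2-formyl-3-arylcyclopropane-1,1-dicarboxylate
Product: 5 trimethyl (2S,3R)-3-[3-methoxy-4-(methylsulfonyloxy)phenyl]cyclopropane-1,1,2-tricarboxylate
Conditions: 2KHSO5·KHSO4·K2SO4 (Oxone), MeOH, rt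
Reagents that add atoms: methanol, CO
Why: Peroxymonosulfate oxidation of the methyl hemiacetal gives the ester without base, which avoids the base-induced retro-Michael opening of formylcyclopropanes, touches no stereocentre and makes C2 epimerisable for step 6.

Step 4
Reactants: 5 trimethyl (2S,3R)-3-arylcyclopropane-1,1,2-tricarboxylate; 6 guaiacol
Product: 8 dimethyl (1S,2S)-6-hydroxy-7-methoxy-1-[3-methoxy-4-(methylsulfonyloxy)phenyl]-4-oxo-1,2,3,4-tetrahydronaphthalene-2,3-dicarboxylate, via open-chain triester 7 (not isolated)
Conditions: 6 (3 equiv), TfOH (1 equiv), (CF3)2CHOH, 25 °C; then more TfOH (8 equiv), 50 °C, same flask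
Reagents that add atoms: none
Why: Proposed new method: TfOH in (CF3)2CHOH protonates the geminal diester of 5 and polarises the C1–C3 bond, guaiacol attacks C1 through its carbon para to OH from the rear of that bond (SN2-like Friedel–Crafts alkylation, C8a–C1) to give 7, and the malonate of 7 then loses MeOH to an acylium or acylketene that is captured by the neighbouring ring A carbon para to OMe (C4–C4a). The closest known reaction types are the acid-catalysed opening of 2-arylcyclopropane-1,1-diesters by electron-rich arenes and the one-pot alkylation–acylation of arenes with γ-aryl-γ-butyrolactones that gives 4-aryl-1-tetralones, and only their merger on a cyclopropane triester is new. Ring B closes by a 6-exo-trig Friedel–Crafts acylation. C1 is the only fixed new stereocentre and is controlled by inversion at the cyclopropane carbon set in step 2 (attack anti to the malonyl group of an A(1,3)-minimised cation would lead to the same epimer), whereas C3 is a labile β-keto ester centre and C2 is corrected in step 6. Site selectivity on guaiacol follows from OH being the stronger para director for the intermolecular event and from OMe activating the only unhindered ortho carbon for the closure. The mesylate makes ring C a poor donor, so the opening stays stereospecific, and a poor nucleophile, so ring A and not ring C is acylated, while six-membered closure through either of two malonate carbonyls should outrun five-membered closure through the C2 ester, as in the cyclisation of benzylsuccinic acids to tetralones.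

Step 5
Reactants: 8 (1S,2S)-keto diester
Product: 9 dimethyl (1S,2S)-6-hydroxy-7-methoxy-1-[3-methoxy-4-(methylsulfonyloxy)phenyl]-1,2,3,4-tetrahydronaphthalene-2,3-dicarboxylate
Conditions: Et3SiH (4 equiv), CF3CO2H, rt to 50 °C
Reagents that add atoms: none
Why: In this ionic hydrogenation (Kursanov–Parnes type) the ketone para to OMe is protonated, reduced, ionised to the p-methoxybenzylic cation and reduced again to CH2, while esters, mesylate, phenol, C1 and C2 are untouched and the C3 epimers converge in step 6.

Step 6
Reactants: 9 (1S,2S)-diester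
Product: 11 (1S,2R,3R)-6-hydroxy-1-(4-hydroxy-3-methoxyphenyl)-7-methoxy-1,2,3,4-tetrahydronaphthalene-2,3-dicarboxylic acid, via all-trans diester 10 (not isolated)
Conditions: NaOMe (6 equiv), dry MeOH, reflux; then 2 M aq NaOH, reflux; HCl work-up
Reagents that add atoms: sodium hydroxide, [Na+].[OH-]
Why: In this thermodynamic epimerisation through the ester enolates the fixed C1 lets C2 and C3 settle in the all-equatorial 1,2-trans-2,3-trans diester 10, after which hydroxide saponifies both esters and cleaves the aryl mesylate at sulfur.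

Step 7
Reactants: 11 all-trans diacid
Product: 12 (1S,2R,3R)-1-(4-hydroxy-3-methoxyphenyl)-2,3-bis(hydroxymethyl)-7-methoxy-1,2,3,4-tetrahydronaphthalen-6-ol (target)
Conditions: BH3·THF (8 equiv), THF, 0 °C to rt; MeOH quench
Reagents that add atoms: none
Why: Borane reduces both carboxylic acids through acyloxyboranes to primary alcohols without touching a stereocentre or an arene, and the aryl borates formed from the phenols are hydrolysed on work-up.

Compound list
1 | coniferaldehyde, (E)-4-hydroxy-3-methoxycinnamaldehyde | COc1cc(/C=C/C=O)ccc1O | starting material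
2 | (E)-3-methoxy-4-(methylsulfonyloxy)cinnamaldehyde | COc1cc(/C=C/C=O)ccc1OS(C)(=O)=O | intermediate
3 | dimethyl bromomalonate | COC(=O)C(Br)C(=O)OC | starting material
4 | dimethyl (2S,3R)-2-formyl-3-[3-methoxy-4-(methylsulfonyloxy)phenyl]cyclopropane-1,1-dicarboxylate (aryl and formyl trans) | O=C[C@H]1[C@H](c2ccc(OS(C)(=O)=O)c(OC)c2)C1(C(=O)OC)C(=O)OC | intermediate
5 | trimethyl (2S,3R)-3-[3-methoxy-4-(methylsulfonyloxy)phenyl]cyclopropane-1,1,2-tricarboxylate | COC(=O)[C@H]1[C@H](c2ccc(OS(C)(=O)=O)c(OC)c2)C1(C(=O)OC)C(=O)OC | intermediate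
6 | guaiacol, 2-methoxyphenol | COc1ccccc1O | starting material
7 | trimethyl (2S,3R)-3-(4-hydroxy-3-methoxyphenyl)-3-[3-methoxy-4-(methylsulfonyloxy)phenyl]propane-1,1,2-tricarboxylate | COC(=O)C(C(=O)OC)[C@@H](C(=O)OC)[C@H](c1ccc(O)c(OC)c1)c1ccc(OS(C)(=O)=O)c(OC)c1 | intermediate
8 | dimethyl (1S,2S)-6-hydroxy-7-methoxy-1-[3-methoxy-4-(methylsulfonyloxy)phenyl]-4-oxo-1,2,3,4-tetrahydronaphthalene-2,3-dicarboxylate (1,2-cis; C3 labile, keto/enol, unassigned) | COc1cc([C@H]2c3cc(OC)c(O)cc3C(=O)C(C(=O)OC)[C@H]2C(=O)OC)ccc1OS(C)(=O)=O | intermediate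
9 | dimethyl (1S,2S)-6-hydroxy-7-methoxy-1-[3-methoxy-4-(methylsulfonyloxy)phenyl]-1,2,3,4-tetrahydronaphthalene-2,3-dicarboxylate (1,2-cis; C3 epimers, both converge) | COc1cc([C@H]2c3cc(OC)c(O)cc3CC(C(=O)OC)[C@H]2C(=O)OC)ccc1OS(C)(=O)=O | intermediate
10 | dimethyl (1S,2R,3R)-6-hydroxy-7-methoxy-1-[3-methoxy-4-(methylsulfonyloxy)phenyl]-1,2,3,4-tetrahydronaphthalene-2,3-dicarboxylate (all-trans) | COc1cc([C@H]2c3cc(OC)c(O)cc3C[C@@H](C(=O)OC)[C@@H]2C(=O)OC)ccc1OS(C)(=O)=O | intermediate
11 | (1S,2R,3R)-6-hydroxy-1-(4-hydroxy-3-methoxyphenyl)-7-methoxy-1,2,3,4-tetrahydronaphthalene-2,3-dicarboxylic acid | COc1cc([C@H]2c3cc(OC)c(O)cc3C[C@@H](C(=O)O)[C@@H]2C(=O)O)ccc1O | intermediate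
12 | (1S,2R,3R)-1-(4-hydroxy-3-methoxyphenyl)-2,3-bis(hydroxymethyl)-7-methoxy-1,2,3,4-tetrahydronaphthalen-6-ol | COc1cc([C@H]2c3cc(OC)c(O)cc3C[C@@H](CO)[C@@H]2CO)ccc1O | target

Total step count: 7. Longest linear sequence: 7 (steps 1–7; compounds 3 and 6 are bought).

Steps most likely to fail

Step 4 (Proposed new method).
- Five-membered acylation through the C2 ester may compete with the six-membered closure.
- Guaiacol may attack through the carbon ortho to OH or para to OMe.
- The opened cyclopropane may lose a proton to a styrylmalonate.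
- Partial ionisation before C–C bond formation may lower the fidelity at C1. This would surface as loss of enantiopurity after step 6, so the C1 epimer, a diastereomer at the stage of 8, should be removed there.

Fallback: it sets out from 5. Hydrolytic ring opening and lactonisation (TsOH·H2O, wet dioxane, heat), a known reaction of donor–acceptor cyclopropane diesters, gives the γ-aryl-γ-butyrolactone dimethyl (3R)-2-[3-methoxy-4-(methylsulfonyloxy)phenyl]-5-oxotetrahydrofuran-3,4-dicarboxylate F1. F1 and 6 are then submitted to the known one-pot lactone alkylation–acylation in TfOH. After the alkylation C4 is the only free carboxylic acid, which steers the acylation to the six-membered ring. Both bonds to ring A are still made in one operation. The C1 configuration then rests on attack anti to the malonyl group. The fallback comes back to the route at 8.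

Step 6.
- The equilibrium may not lie far enough on the all-trans side.
- Adventitious water may saponify the esters early and freeze the 1,2-cis isomer.
- Methyl methanesulfonate formed from mesylate and methoxide may methylate a phenoxide.

Fallback: it sets out from 9 and moves the epimerisation to the aldehyde oxidation level.
- i-Bu2AlH (CH2Cl2, −78 °C) gives the 1,2-cis dialdehyde F4.
- DBU in CH2Cl2 equilibrates the far more acidic formyl-bearing centres to the all-trans dialdehyde F5.
- NaBH4 in MeOH gives the all-trans diol mesylate F6.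
- Aqueous NaOH in MeOH at reflux removes the mesylate, and the fallback comes back to the route at 12.

Step 5.
- The enolised β-keto ester may be slow to protonate.
- The benzylic alcohol may eliminate to a conjugated dihydronaphthalene ester that resists ionic hydrogenation.

Fallback: it sets out from 8 and uses that elimination on purpose.
- NaBH4 (MeOH, 0 °C) gives the benzylic alcohol F2.
- TsOH·H2O in toluene at reflux dehydrates it to the 1,2-dihydronaphthalene diester F3.
- Hydrogenation over Pd/C (H2, EtOAc) saturates C3=C4. The facial outcome at C3 is irrelevant because of step 6, and the fallback comes back to the route at 9.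

Further compounds
F1 | step 4 | dimethyl (3R)-2-[3-methoxy-4-(methylsulfonyloxy)phenyl]-5-oxotetrahydrofuran-3,4-dicarboxylate (carbinol carbon and malonate carbon unassigned) | COC(=O)C1C(=O)OC(c2ccc(OS(C)(=O)=O)c(OC)c2)[C@@H]1C(=O)OC
F2 | step 5 | dimethyl (1S,2S)-4,6-dihydroxy-7-methoxy-1-[3-methoxy-4-(methylsulfonyloxy)phenyl]-1,2,3,4-tetrahydronaphthalene-2,3-dicarboxylate (C3 and C4 unassigned) | COc1cc([C@H]2c3cc(OC)c(O)cc3C(O)C(C(=O)OC)[C@H]2C(=O)OC)ccc1OS(C)(=O)=O
F3 | step 5 | dimethyl (1S,2S)-6-hydroxy-7-methoxy-1-[3-methoxy-4-(methylsulfonyloxy)phenyl]-1,2-dihydronaphthalene-2,3-dicarboxylate | COc1cc([C@H]2c3cc(OC)c(O)cc3C=C(C(=O)OC)[C@H]2C(=O)OC)ccc1OS(C)(=O)=O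
F4 | step 6 | (1S,2S)-6-hydroxy-7-methoxy-1-[3-methoxy-4-(methylsulfonyloxy)phenyl]-1,2,3,4-tetrahydronaphthalene-2,3-dicarbaldehyde (C3 unassigned) | COc1cc([C@H]2c3cc(OC)c(O)cc3CC(C=O)[C@H]2C=O)ccc1OS(C)(=O)=O
F5 | step 6 | (1S,2R,3R)-6-hydroxy-7-methoxy-1-[3-methoxy-4-(methylsulfonyloxy)phenyl]-1,2,3,4-tetrahydronaphthalene-2,3-dicarbaldehyde | COc1cc([C@H]2c3cc(OC)c(O)cc3C[C@@H](C=O)[C@@H]2C=O)ccc1OS(C)(=O)=O
F6 | step 6 | 4-[(1S,2R,3R)-6-hydroxy-2,3-bis(hydroxymethyl)-7-methoxy-1,2,3,4-tetrahydronaphthalen-1-yl]-2-methoxyphenyl methanesulfonate | COc1cc([C@H]2c3cc(OC)c(O)cc3C[C@@H](CO)[C@@H]2CO)ccc1OS(C)(=O)=O
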